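## Analysis of the target

The target is an isoflavone: a chromen-4-one (rings A and C) with a 2,4-dihydroxyphenyl group (ring B) on C3. Ring A is fully substituted, with the hydrogen-bonded 5-OH, a 3-methylbut-2-enyl (prenyl) group on C6, the 7-OH, and a 2-hydroxy-3-methylbut-3-enyl chain on C8. The only stereocentre is the secondary carbinol carbon of the C8 chain; it is R, allylic and homobenzylic, and has no stereochemical neighbour, so a reagent has to set it. The sensitive groups are four phenols (base and air), two ortho-alkenyl phenol units that close to chromans or dihydrofurans under acid, and the carbinol itself, which lies next to the free 7-OH and an isopropenyl group and would ionise or cyclise under acid. The synthesis is hard for two reasons. The C6 and C8 chains are both five-carbon units with the same first CH2, and they must be placed on two electronically similar ring-A carbons without exchange. The stereocentre must also be made in one chain while the other, a plain trisubstituted alkene, stays untouched. The strategy rests on the C8 chain: its carbinol carbon and isopropenyl group are what a 2,3-epoxy alcohol gives on reductive transposition. The chain is therefore carried as an (E)-4-hydroxy-3-methylbut-2-enyl group, whose primary hydroxyl lets a chiral titanium tartrate complex find this alkene and ignore the C6 prenyl group.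

## Retrosynthetic reasoning

21 from 20. The last disconnection is the three aryl O–Si bonds. Silyl ethers are chosen because buffered fluoride is the one deprotection that neither the ortho-prenyl phenol nor the allylic carbinol can be harmed by.

20 from 19 and 18. The isopropenyl carbinol is traced back to a 2,3-epoxy alcohol. The terminal alkene carbon of 20 is the former CH2OH carbon of 18, and the carbinol C–O bond is the ring-side C–O bond of the oxirane. Going forward, the primary alcohol of 18 becomes the iodide 19, and zinc expels the distal oxirane oxygen together with iodide. The alkene position is then unambiguous, and the stereocentre is one that the epoxidation has already fixed.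

18 from 17. The two oxirane C–O bonds are cut to give the E-allylic alcohol 17. This is the point of the plan. The forward reaction must oxidise one of two trisubstituted alkenes and choose one face of it. A hydroxyl-directed titanium tartrate epoxidation does both, because only the C8 chain carries an allylic hydroxyl.

17 from 16, and 16 from 14 and 15. The chain C=C bond is cut by cross-metathesis between the terminal allyl group of 14 and 15, which gives the E-enal 16. A 1,2-reduction then gives 17. An allyl group is used as the placeholder at C8 because it is the only partner that a ruthenium alkylidene engages much faster than the prenyl group.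

14 from 13, 12, 11, and 9 with 10. The C6–CH2 bond is cut by a [3,3] shift. The 7-O-(1,1-dimethylallyl) ether 12 can only aromatise by delivering a normal prenyl group to C6, because C8 is already substituted. Ether 12 comes from the propargyl ether 11, made from phenol 9 and chloride 10. The 7-OH of 13 is then silylated to give 14, since a free phenol next to the later oxirane would open it.

9 from 8, 7, and 5 with 6. The C8–CH2 bond is cut by a first [3,3] shift of the 7-O-allyl ether 8. Allyl goes in first and prenyl second, so that the slower-migrating group occupies C8 before the faster-migrating tertiary ether is heated. The ring-B phenols are silylated (7 to 8) before the shift, so that afterwards O7 is the only reactive oxygen. Triisopropylsilyl is used on ring B because it withstands 200 °C and the amidine base of the next etherification. The 7-O-allyl ether 7 comes from tetraol 5 and 6 on the strength of the much higher acidity of the 7-OH.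

5 from 4, and 4 from 1 and 2 through 3. Ring C is cut at O1–C2 and C2–C3 (a one-carbon electrophile) and at the C4–C4a acyl bond. This leads to deoxybenzoin 3 and on to 1 and 2. The ring-B oxygens are carried as methyl ethers through this stage, because a free 2-hydroxyl would cyclise onto the deoxybenzoin ketone. They are removed (4 to 5) before any alkene is present.

## Alternatives that were turned down

Alternative 1: The O1–C8a aryl ether bond of ring C is disconnected. The forward key step is an intramolecular nucleophilic aromatic substitution. The enolate oxygen of formyl ketone A2 displaces fluoride under mild carbonate conditions and gives the fully protected isoflavone A1. A2 is a deoxybenzoin with a formyl group on its methylene carbon and fluorine on the future C8a, ortho to the ketone.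
- For it: the fluorine decides which ortho carbon becomes C8a, so the C6 and C8 chains cannot be interchanged. On this point it is stronger than the chosen route, whose two sigmatropic shifts depend on the intrinsic preferences of ring A. The closure is mild, and ortho-fluoro aryl ketones are good substrates even on an electron-rich ring.
- Against it: A2 is a hexasubstituted benzene. Fluorine, two different five-carbon chains, two protected phenols and the acyl group all have to be placed by a long linear sequence, and the carbinol stereocentre must come from a separate asymmetric step. The four methoxymethyl ethers of A1 leave only under acid, which the ortho-prenyl phenol and the allylic carbinol next to O7 do not tolerate.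
- Comparison: the chosen strategy accepts a regiochemical risk in the Claisen steps. In return it builds the ring system in one operation from two purchased aromatics, makes the stereocentre late with a reagent that also tells the chains apart, and ends with buffered fluoride.

Alternative 2: Ring A is taken apart into a pyranone and an alkyne by cutting C5–C6, C7–C8 and C4a–C5. Forward, irradiation of diazo ketone A4 induces a Wolff shift to a ketene. In A4 the diazoacyl group sits on C2 of a 5-aryl-4-pyranone and already carries the silylated side chain. The prenyl-substituted siloxyalkyne A5 traps the ketene by [2+2] addition, four-electron ring opening and six-electron closure (Danheiser benzannulation), giving A3 with the C5 phenol free.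
- For it: it is the most convergent plan and makes the hexasubstituted ring in one operation. The alkyne polarity fixes prenyl at C6 and oxygen at C7, and the diazo carbon fixes the side chain at C8. On convergence and regiochemical certainty it is stronger than the chosen route.
- Against it: A4 needs an acyl pyranone and a diazo transfer next to a silyloxy stereocentre that must again be made elsewhere. The ketene can add to the isopropenyl or prenyl alkenes, the aryl pyranone absorbs where the diazo ketone does, and A5 is a sensitive reagent that needs its own synthesis.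
- Comparison: it would take more steps in total and two unusual reagents, against fifteen conventional operations. The chosen route offers simple starting materials and a late, reagent-controlled stereocentre in place of convergence.

Alternative 3: The C4a–C5 bond is cut, which unravels ring A into a β-keto ester chain on C2 of the 5-aryl-4-pyranone, as in A7. Forward, a lithium silylamide base turns A7 into an extended enolate that runs through the pyranone. Its ring carbon, the future C4a, attacks the ester in a Claisen (Dieckmann-type) condensation, and enolisation gives A6 with both the 5-OH and the 7-OH free.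
- For it: it follows the polyketide logic of the natural product and needs no protecting group on ring A. Like the other two alternatives it leaves no doubt which carbon bears which chain. On these points it is stronger than the chosen route.
- Against it: A7 has two epimerisable carbons and is most acidic at the wrong one (between ketone and ester). C-acylation at the pyranone carbon therefore needs a polyanion and competes with O-acylation and retro-Claisen cleavage. The acyclic precursor must be built by successive acylations that each carry a branched chain. The aryl silyl ethers and the silyloxy stereocentre have to survive excess strong base.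
- Comparison: its main uncertainty is a ring closure on a chain this substituted. The chosen route keeps its uncertainty in a well-understood epoxidation and in two pericyclic steps. It is weaker only in that O7 has to be protected and released.

Key step: step 12

Assumption: the carbinol configuration read from the target SMILES is R; compounds 1, 2, 6, 10 and 15 are taken as purchased.

## Route

Step 1
Reactants: 1 phloroglucinol; 2 2-(2,4-dimethoxyphenyl)acetic acid
Product: 4 5,7-dihydroxy-2',4'-dimethoxyisoflavone, via deoxybenzoin 3 (not isolated)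
Conditions: BF3·OEt2 (solvent), 85 °C; then DMF, MsCl, 70 °C (one pot)
Reagents that add atoms: N,N-dimethylformamide, CN(C)C=O (its formyl carbon becomes C2)
Why: Friedel–Crafts (Houben–Hoesch-type) C-acylation of the symmetrical triol gives deoxybenzoin 3; the iminium formed from DMF and MsCl then formylates its activated methylene, and an ortho hydroxyl closes the pyranone with loss of dimethylamine (one-pot deoxybenzoin isoflavone synthesis). The methyl ethers keep the ring-B 2-oxygen from cyclising onto the ketone.

Step 2
Reactants: 4 5,7-dihydroxy-2',4'-dimethoxyisoflavone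
Product: 5 5,7,2',4'-tetrahydroxyisoflavone
Conditions: BBr3, CH2Cl2, −78 °C to rt; MeOH, H2O
Reagents that add atoms: none
Why: Lewis-acid cleavage of the two aryl methyl ethers (bromide attacks the O-methyl of the boron complex). It is placed here because the pyranone tolerates BBr3 and no alkene is yet present.

Step 3
Reactants: 5 5,7,2',4'-tetrahydroxyisoflavone; 6 allyl bromide
Product: 7 7-allyloxy-5,2',4'-trihydroxyisoflavone
Conditions: K2CO3 (1.0 equiv), DMF, 0 °C to rt
Reagents that add atoms: none
Why: Williamson ether synthesis. The 7-OH is a vinylogous carboxylic acid, about two to three pKa units more acidic than the ring-B phenols and far more than the chelated 5-OH, so one equivalent of carbonate should form and alkylate the 7-phenoxide.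

Step 4
Reactants: 7 7-allyloxy-5,2',4'-trihydroxyisoflavone
Product: 8 7-allyloxy-5-hydroxy-2',4'-bis(triisopropylsilyloxy)isoflavone
Conditions: TIPSCl (2.5 equiv), imidazole, DMF, rt
Reagents that add atoms: triisopropylsilyl chloride, CC(C)[Si](Cl)(C(C)C)C(C)C
Why: Silylation of the two free ring-B phenols; the 5-OH, locked in a hydrogen bond to the C4 carbonyl, should not react. Triisopropylsilyl is used for its stability to 200 °C and to DBU.

Step 5
Reactants: 8 7-allyloxy-5-hydroxy-2',4'-bis(triisopropylsilyloxy)isoflavone
Product: 9 8-allyl-5,7-dihydroxy-2',4'-bis(triisopropylsilyloxy)isoflavone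
Conditions: PhNEt2, 200 °C, sealed tube, Ar
Reagents that add atoms: none
Why: Aromatic Claisen rearrangement ([3,3] shift, then tautomerisation to the phenol). In 5-hydroxy-7-allyloxy chromones the shift is expected to go mainly to C8, the ortho carbon on the ring-oxygen side; any C6 isomer would be removed here.

Step 6
Reactants: 9 8-allyl-5,7-dihydroxy-2',4'-bis(triisopropylsilyloxy)isoflavone; 10 3-chloro-3-methylbut-1-yne
Product: 11 8-allyl-5-hydroxy-7-(2-methylbut-3-yn-2-yloxy)-2',4'-bis(triisopropylsilyloxy)isoflavone
Conditions: CuCl2·2H2O (1 mol%), DBU, MeCN, 0 °C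
Reagents that add atoms: none
Why: Copper-catalysed propargylic etherification: a copper acetylide ionises the tertiary chloride and the phenoxide adds at the tertiary carbon. Only the 7-OH is free and acidic; the chelated 5-OH and the silyl ethers should be left alone.

Step 7
Reactants: 11 8-allyl-5-hydroxy-7-(2-methylbut-3-yn-2-yloxy)-2',4'-bis(triisopropylsilyloxy)isoflavone
Product: 12 8-allyl-5-hydroxy-7-(2-methylbut-3-en-2-yloxy)-2',4'-bis(triisopropylsilyloxy)isoflavone
Conditions: H2 (1 atm), Pd/CaCO3 poisoned with Pb(OAc)2 (Lindlar catalyst), quinoline, EtOAc, rt, stopped after 1 equiv H2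
Reagents that add atoms: none
Why: Lindlar semihydrogenation. The terminal alkyne binds the poisoned palladium far more strongly than the monosubstituted alkene of the allyl group, so the alkyne should be reduced first.

Step 8
Reactants: 12 8-allyl-5-hydroxy-7-(2-methylbut-3-en-2-yloxy)-2',4'-bis(triisopropylsilyloxy)isoflavone
Product: 13 8-allyl-5,7-dihydroxy-6-(3-methylbut-2-enyl)-2',4'-bis(triisopropylsilyloxy)isoflavone
Conditions: o-xylene, 130 °C, sealed tube, Ar
Reagents that add atoms: none
Why: Aromatic Claisen rearrangement of the 1,1-dimethylallyl ether. The [3,3] shift inverts the allyl unit, so a normal prenyl group arrives at C6, the only unsubstituted ortho carbon. Tertiary ethers of this kind rearrange well below the temperature at which an O-allyl ether reacts.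

Step 9
Reactants: 13 8-allyl-5,7-dihydroxy-6-(3-methylbut-2-enyl)-2',4'-bis(triisopropylsilyloxy)isoflavone
Product: 14 8-allyl-7-(tert-butyldimethylsilyloxy)-5-hydroxy-6-(3-methylbut-2-enyl)-2',4'-bis(triisopropylsilyloxy)isoflavone
Conditions: TBSOTf (1.2 equiv), 2,6-lutidine, CH2Cl2, −78 to 0 °C
Reagents that add atoms: tert-butyldimethylsilyl trifluoromethanesulfonate, CC(C)(C)[Si](C)(C)OS(=O)(=O)C(F)(F)F
Why: Silylation of the hindered but acidic 7-OH with the silyl triflate; the chelated 5-OH is much less reactive. The ether is needed because a free 7-OH would open the oxirane made in step 12.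

Step 10
Reactants: 14 8-allyl-7-(tert-butyldimethylsilyloxy)-5-hydroxy-6-(3-methylbut-2-enyl)-2',4'-bis(triisopropylsilyloxy)isoflavone; 15 methacrolein
Product: 16 (E)-2-methyl-4-[7-(tert-butyldimethylsilyloxy)-5-hydroxy-6-(3-methylbut-2-enyl)-2',4'-bis(triisopropylsilyloxy)isoflavon-8-yl]but-2-enal
Conditions: second-generation Hoveyda–Grubbs catalyst (5 mol%), 1,4-benzoquinone (10 mol%), 15 (10 equiv), CH2Cl2, 40 °C
Reagents that add atoms: none
Why: Olefin cross-metathesis. The monosubstituted allyl alkene loads the ruthenium quickly, 15 does not homodimerise, and the trisubstituted enal forms as the more stable E isomer. The prenyl alkene reacts far more slowly, and benzoquinone suppresses allyl-to-propenyl isomerisation.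

Step 11
Reactants: 16 the E-enal
Product: 17 7-(tert-butyldimethylsilyloxy)-5-hydroxy-8-[(E)-4-hydroxy-3-methylbut-2-enyl]-6-(3-methylbut-2-enyl)-2',4'-bis(triisopropylsilyloxy)isoflavone
Conditions: NaBH4, CeCl3·7H2O, MeOH–THF, −40 °C
Reagents that add atoms: none
Why: Luche 1,2-reduction of the enal. The chelated pyranone carbonyl (a vinylogous ester) should not be reduced at this temperature, and the E geometry is untouched.

Step 12
Reactants: 17 the E-allylic alcohol
Product: 18 7-(tert-butyldimethylsilyloxy)-5-hydroxy-8-{[(2R,3R)-3-(hydroxymethyl)-3-methyloxiran-2-yl]methyl}-6-(3-methylbut-2-enyl)-2',4'-bis(triisopropylsilyloxy)isoflavone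
Conditions: Ti(OiPr)4 (2.0 equiv), D-(−)-diethyl tartrate (2.4 equiv), t-BuOOH (3 equiv, anhydrous), 4 Å molecular sieves, CH2Cl2, −20 °C; aqueous tartaric acid work-up
Reagents that add atoms: tert-butyl hydroperoxide, CC(C)(C)OO
Why: Sharpless–Katsuki asymmetric epoxidation of an E-2-methyl-3-alkyl allylic alcohol, a favourable substrate class for this reaction. The primary alkoxide of 17 and the tert-butyl peroxide replace isopropoxide on one tetravalent titanium of the tartrate-bridged dimer, and the distal peroxide oxygen passes to the bound alkene. The oxirane closes by concerted syn addition of that one oxygen to both alkene carbons (a [2+1] closure), so the E geometry becomes the trans relation of CH2OH and the ring-A CH2. Both new stereocentres are set by the tartrate: the D-(−) ester gives the (2R,3R) series with E-2-methylalk-2-en-1-ols (the L-(+) ester gives 2S,3S), and R at the ring-side oxirane carbon is the configuration of the carbinol in 21. The step needs chemoselectivity between two trisubstituted alkenes; the directing hydroxyl secures it, because the C6 prenyl group and the C2=C3 bond of ring C are not held on titanium by an allylic alkoxide and are not oxidised at −20 °C. The 5-OH and C4 carbonyl will bind one titanium as a chelate, so more than one equivalent of complex is used, with tartrate in excess of titanium so that no ligand-free titanium is left to run a background reaction. The 7-O-silyl ether keeps the neighbouring phenol from opening the new oxirane.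

Step 13
Reactants: 18 the (2R,3R)-epoxy alcohol
Product: 19 7-(tert-butyldimethylsilyloxy)-5-hydroxy-8-{[(2R,3S)-3-(iodomethyl)-3-methyloxiran-2-yl]methyl}-6-(3-methylbut-2-enyl)-2',4'-bis(triisopropylsilyloxy)isoflavone
Conditions: I2, PPh3, imidazole, THF, 0 °C
Reagents that add atoms: iodine, II
Why: Appel-type iodination (Garegg–Samuelsson conditions) of the primary alcohol through its alkoxyphosphonium salt; imidazole buffers the acid so the oxirane survives. No stereocentre is touched; the descriptor of the quaternary carbon changes only because CH2I outranks the ring carbon.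

Step 14
Reactants: 19 the epoxy iodide
Product: 20 7-(tert-butyldimethylsilyloxy)-5-hydroxy-8-[(2R)-2-hydroxy-3-methylbut-3-enyl]-6-(3-methylbut-2-enyl)-2',4'-bis(triisopropylsilyloxy)isoflavone
Conditions: activated Zn dust, EtOH–THF, 60 °C
Reagents that add atoms: none
Why: Reductive ring opening of a 2,3-epoxy iodide: zinc inserts into the carbon–iodine bond and β-elimination expels the distal oxirane oxygen, forming the isopropenyl group. The C–O bond at the ring-side carbon is not broken, so its R configuration is kept.

Step 15
Reactants: 20 the tris-silyl ether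
Product: 21 5,7,2',4'-tetrahydroxy-8-[(2R)-2-hydroxy-3-methylbut-3-enyl]-6-(3-methylbut-2-enyl)isoflavone
Conditions: TBAF (4 equiv), AcOH (4 equiv), THF, 0 °C
Reagents that add atoms: none
Why: Fluoride cleavage of the three aryl silyl ethers. Acetic acid buffers the phenoxides against oxidation, and the absence of strong acid protects the ortho-prenyl phenol and the allylic carbinol.

## Compound list

1 | phloroglucinol (benzene-1,3,5-triol) | Oc1cc(O)cc(O)c1 | starting material
2 | 2-(2,4-dimethoxyphenyl)acetic acid | COc1ccc(CC(=O)O)c(OC)c1 | starting material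
3 | 2-(2,4-dimethoxyphenyl)-1-(2,4,6-trihydroxyphenyl)ethanone (deoxybenzoin) | COc1ccc(CC(=O)c2c(O)cc(O)cc2O)c(OC)c1 | intermediate (not isolated)
4 | 5,7-dihydroxy-2',4'-dimethoxyisoflavone [3-(2,4-dimethoxyphenyl)-5,7-dihydroxychromen-4-one] | COc1ccc(-c2coc3cc(O)cc(O)c3c2=O)c(OC)c1 | intermediate
5 | 5,7,2',4'-tetrahydroxyisoflavone | O=c1c(-c2ccc(O)cc2O)coc2cc(O)cc(O)c12 | intermediate
6 | allyl bromide (3-bromoprop-1-ene) | C=CCBr | starting material
7 | 7-allyloxy-5,2',4'-trihydroxyisoflavone | C=CCOc1cc(O)c2c(=O)c(-c3ccc(O)cc3O)coc2c1 | intermediate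
8 | 7-allyloxy-5-hydroxy-2',4'-bis(triisopropylsilyloxy)isoflavone | C=CCOc1cc(O)c2c(=O)c(-c3ccc(O[Si](C(C)C)(C(C)C)C(C)C)cc3O[Si](C(C)C)(C(C)C)C(C)C)coc2c1 | intermediate
9 | 8-allyl-5,7-dihydroxy-2',4'-bis(triisopropylsilyloxy)isoflavone | C=CCc1c(O)cc(O)c2c(=O)c(-c3ccc(O[Si](C(C)C)(C(C)C)C(C)C)cc3O[Si](C(C)C)(C(C)C)C(C)C)coc12 | intermediate
10 | 3-chloro-3-methylbut-1-yne | C#CC(C)(C)Cl | starting material
11 | 8-allyl-5-hydroxy-7-(2-methylbut-3-yn-2-yloxy)-2',4'-bis(triisopropylsilyloxy)isoflavone | C#CC(C)(C)Oc1cc(O)c2c(=O)c(-c3ccc(O[Si](C(C)C)(C(C)C)C(C)C)cc3O[Si](C(C)C)(C(C)C)C(C)C)coc2c1CC=C | intermediate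
12 | 8-allyl-5-hydroxy-7-(2-methylbut-3-en-2-yloxy)-2',4'-bis(triisopropylsilyloxy)isoflavone | C=CC(C)(C)Oc1cc(O)c2c(=O)c(-c3ccc(O[Si](C(C)C)(C(C)C)C(C)C)cc3O[Si](C(C)C)(C(C)C)C(C)C)coc2c1CC=C | intermediate
13 | 8-allyl-5,7-dihydroxy-6-(3-methylbut-2-enyl)-2',4'-bis(triisopropylsilyloxy)isoflavone | C=CCc1c(O)c(CC=C(C)C)c(O)c2c(=O)c(-c3ccc(O[Si](C(C)C)(C(C)C)C(C)C)cc3O[Si](C(C)C)(C(C)C)C(C)C)coc12 | intermediate
14 | 8-allyl-7-(tert-butyldimethylsilyloxy)-5-hydroxy-6-(3-methylbut-2-enyl)-2',4'-bis(triisopropylsilyloxy)isoflavone | C=CCc1c(O[Si](C)(C)C(C)(C)C)c(CC=C(C)C)c(O)c2c(=O)c(-c3ccc(O[Si](C(C)C)(C(C)C)C(C)C)cc3O[Si](C(C)C)(C(C)C)C(C)C)coc12 | intermediate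
15 | methacrolein (2-methylprop-2-enal) | C=C(C)C=O | starting material
16 | (E)-2-methyl-4-[7-(tert-butyldimethylsilyloxy)-5-hydroxy-6-(3-methylbut-2-enyl)-2',4'-bis(triisopropylsilyloxy)isoflavon-8-yl]but-2-enal | O=C/C(C)=C/Cc1c(O[Si](C)(C)C(C)(C)C)c(CC=C(C)C)c(O)c2c(=O)c(-c3ccc(O[Si](C(C)C)(C(C)C)C(C)C)cc3O[Si](C(C)C)(C(C)C)C(C)C)coc12 | intermediate
17 | 7-(tert-butyldimethylsilyloxy)-5-hydroxy-8-[(E)-4-hydroxy-3-methylbut-2-enyl]-6-(3-methylbut-2-enyl)-2',4'-bis(triisopropylsilyloxy)isoflavone | OC/C(C)=C/Cc1c(O[Si](C)(C)C(C)(C)C)c(CC=C(C)C)c(O)c2c(=O)c(-c3ccc(O[Si](C(C)C)(C(C)C)C(C)C)cc3O[Si](C(C)C)(C(C)C)C(C)C)coc12 | intermediate (key-step precursor)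
18 | 7-(tert-butyldimethylsilyloxy)-5-hydroxy-8-{[(2R,3R)-3-(hydroxymethyl)-3-methyloxiran-2-yl]methyl}-6-(3-methylbut-2-enyl)-2',4'-bis(triisopropylsilyloxy)isoflavone | OC[C@@]1(C)O[C@@H]1Cc1c(O[Si](C)(C)C(C)(C)C)c(CC=C(C)C)c(O)c2c(=O)c(-c3ccc(O[Si](C(C)C)(C(C)C)C(C)C)cc3O[Si](C(C)C)(C(C)C)C(C)C)coc12 | intermediate (key-step product)
19 | 7-(tert-butyldimethylsilyloxy)-5-hydroxy-8-{[(2R,3S)-3-(iodomethyl)-3-methyloxiran-2-yl]methyl}-6-(3-methylbut-2-enyl)-2',4'-bis(triisopropylsilyloxy)isoflavone | IC[C@@]1(C)O[C@@H]1Cc1c(O[Si](C)(C)C(C)(C)C)c(CC=C(C)C)c(O)c2c(=O)c(-c3ccc(O[Si](C(C)C)(C(C)C)C(C)C)cc3O[Si](C(C)C)(C(C)C)C(C)C)coc12 | intermediate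
20 | 7-(tert-butyldimethylsilyloxy)-5-hydroxy-8-[(2R)-2-hydroxy-3-methylbut-3-enyl]-6-(3-methylbut-2-enyl)-2',4'-bis(triisopropylsilyloxy)isoflavone | C=C(C)[C@H](O)Cc1c(O[Si](C)(C)C(C)(C)C)c(CC=C(C)C)c(O)c2c(=O)c(-c3ccc(O[Si](C(C)C)(C(C)C)C(C)C)cc3O[Si](C(C)C)(C(C)C)C(C)C)coc12 | intermediate
21 | 5,7,2',4'-tetrahydroxy-8-[(2R)-2-hydroxy-3-methylbut-3-enyl]-6-(3-methylbut-2-enyl)isoflavone (CNP0140295.1) | C=C(C)[C@H](O)Cc1c(O)c(CC=C(C)C)c(O)c2c(=O)c(-c3ccc(O)cc3O)coc12 | target

## Step count and least certain steps

Total: 15 steps. Longest linear sequence: 15 steps (1 and 2 to 21).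

Step 12 (key step). The most likely failure is sequestration of titanium by the 5-OH and C4 carbonyl chelate. That would slow the directed reaction and leave ligand-poor titanium to run a less selective background epoxidation, eroding enantiomeric purity. A second failure is Lewis-acid opening of the trisubstituted oxirane under the stoichiometric conditions.
Fallback, from 16 back to 18: the enal is epoxidised without any metal. Aqueous H2O2 and a 9-amino-9-deoxy-epi-cinchona primary amine salt (iminium activation of α-branched enals; the pseudoenantiomer of the amine is chosen for the required sense) would give (2S,3R)-3-{[7-(tert-butyldimethylsilyloxy)-5-hydroxy-6-(3-methylbut-2-enyl)-2',4'-bis(triisopropylsilyloxy)isoflavon-8-yl]methyl}-2-methyloxirane-2-carbaldehyde F1. NaBH4 in MeOH at −20 °C then reduces F1 to 18. The prenyl group is not an enal and stays untouched.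

Step 8. The 1,1-dimethylallyl group can also attack the substituted C8. The resulting 8,8-disubstituted dienone cannot aromatise, and it can send its allyl group back to O7. That crossover would divert material into a 7-O-allyl-8-prenyl ether; at higher temperature this ether would scramble the two chains. Loss of the tertiary group as isoprene is a second drain.
Fallback, from 9 back to 13: a stepwise oxygen-to-carbon transfer that does not pass through a [3,3] dienone. Etherification of 9 with 1-bromo-3-methylbut-2-ene and K2CO3 in acetone gives 8-allyl-5-hydroxy-7-(3-methylbut-2-enyloxy)-2',4'-bis(triisopropylsilyloxy)isoflavone F2. Montmorillonite K10 clay in CH2Cl2 at 0 °C then moves the prenyl group of F2 to C6, the only free ortho carbon, by an ion-pair [1,3] shift, giving 13.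

Step 5. The allyl group may migrate partly to C6, because the two ortho carbons of O7 differ only modestly. That would cost material and require a separation of regioisomers.
Fallback, from 8 back to 13: C6 is blocked before the shift. Iodination of 8 with benzyltrimethylammonium dichloroiodate and CaCO3 in CH2Cl2–MeOH attacks ortho to the free 5-OH and gives 7-allyloxy-5-hydroxy-6-iodo-2',4'-bis(triisopropylsilyloxy)isoflavone F3. Heating F3 in PhNEt2 can move the allyl group only to C8, giving 8-allyl-5,7-dihydroxy-6-iodo-2',4'-bis(triisopropylsilyloxy)isoflavone F4. Stille coupling of F4 with tributyl(3-methylbut-2-enyl)stannane and Pd(PPh3)4 in DMF puts the prenyl group on C6 and gives 13. This also bypasses steps 6 to 8.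

Step 3. Over-alkylation at the ring-B phenols may occur, because selectivity rests only on the acidity gap between the 7-OH and the other phenols.
Fallback, from 5 back to 8: protect everything, then unmask the most labile position. Exhaustive silylation of 5 (TIPSCl, imidazole, DMF) gives 5-hydroxy-7,2',4'-tris(triisopropylsilyloxy)isoflavone F5. One equivalent of CsF with allyl bromide in DMF at 0 °C then cleaves only the 7-O-silyl ether of F5, whose phenoxide is the best leaving group, and allylates it in the same flask to give 8.

Step 7. Over-reduction of the allyl or the new vinyl group may occur once the alkyne is consumed.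
Fallback, from 9 back to 12: the hydrogenation is avoided, and steps 6 and 7 are replaced. Tsuji–Trost O-allylation of 9 with tert-butyl 2-methylbut-3-en-2-yl carbonate F6 (made from 2-methylbut-3-en-2-ol and di-tert-butyl dicarbonate) and Pd(PPh3)4 in THF at 0 °C, under kinetic control at the tertiary terminus, gives 12 directly.

## Further compounds

F1 | step 12 | (2S,3R)-3-{[7-(tert-butyldimethylsilyloxy)-5-hydroxy-6-(3-methylbut-2-enyl)-2',4'-bis(triisopropylsilyloxy)isoflavon-8-yl]methyl}-2-methyloxirane-2-carbaldehyde | O=C[C@@]1(C)O[C@@H]1Cc1c(O[Si](C)(C)C(C)(C)C)c(CC=C(C)C)c(O)c2c(=O)c(-c3ccc(O[Si](C(C)C)(C(C)C)C(C)C)cc3O[Si](C(C)C)(C(C)C)C(C)C)coc12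
F2 | step 8 | 8-allyl-5-hydroxy-7-(3-methylbut-2-enyloxy)-2',4'-bis(triisopropylsilyloxy)isoflavone | CC(C)=CCOc1cc(O)c2c(=O)c(-c3ccc(O[Si](C(C)C)(C(C)C)C(C)C)cc3O[Si](C(C)C)(C(C)C)C(C)C)coc2c1CC=C
F3 | step 5 | 7-allyloxy-5-hydroxy-6-iodo-2',4'-bis(triisopropylsilyloxy)isoflavone | C=CCOc1c(I)c(O)c2c(=O)c(-c3ccc(O[Si](C(C)C)(C(C)C)C(C)C)cc3O[Si](C(C)C)(C(C)C)C(C)C)coc2c1
F4 | step 5 | 8-allyl-5,7-dihydroxy-6-iodo-2',4'-bis(triisopropylsilyloxy)isoflavone | C=CCc1c(O)c(I)c(O)c2c(=O)c(-c3ccc(O[Si](C(C)C)(C(C)C)C(C)C)cc3O[Si](C(C)C)(C(C)C)C(C)C)coc12
F5 | step 3 | 5-hydroxy-7,2',4'-tris(triisopropylsilyloxy)isoflavone | CC(C)[Si](Oc1cc(O)c2c(=O)c(-c3ccc(O[Si](C(C)C)(C(C)C)C(C)C)cc3O[Si](C(C)C)(C(C)C)C(C)C)coc2c1)(C(C)C)C(C)C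
F6 | step 7 | tert-butyl 2-methylbut-3-en-2-yl carbonate | C=CC(C)(C)OC(=O)OC(C)(C)C
A1 | alternative 1 | 5,7,2',4'-tetrakis(methoxymethoxy)-8-[(2R)-2-(tert-butyldimethylsilyloxy)-3-methylbut-3-enyl]-6-(3-methylbut-2-enyl)isoflavone | C=C(C)[C@H](O[Si](C)(C)C(C)(C)C)Cc1c(OCOC)c(CC=C(C)C)c(OCOC)c2c(=O)c(-c3ccc(OCOC)cc3OCOC)coc12
A2 | alternative 1 | 2-[2,4-bis(methoxymethoxy)phenyl]-3-{2-fluoro-4,6-bis(methoxymethoxy)-5-(3-methylbut-2-enyl)-3-[(2R)-2-(tert-butyldimethylsilyloxy)-3-methylbut-3-enyl]phenyl}-3-oxopropanal (formyl tautomer) | C=C(C)[C@H](O[Si](C)(C)C(C)(C)C)Cc1c(F)c(C(=O)C(C=O)c2ccc(OCOC)cc2OCOC)c(OCOC)c(CC=C(C)C)c1OCOC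
A3 | alternative 2 | 5-hydroxy-7-(triisopropylsilyloxy)-2',4'-bis(tert-butyldimethylsilyloxy)-8-[(2R)-2-(tert-butyldimethylsilyloxy)-3-methylbut-3-enyl]-6-(3-methylbut-2-enyl)isoflavone | C=C(C)[C@H](O[Si](C)(C)C(C)(C)C)Cc1c(O[Si](C(C)C)(C(C)C)C(C)C)c(CC=C(C)C)c(O)c2c(=O)c(-c3ccc(O[Si](C)(C)C(C)(C)C)cc3O[Si](C)(C)C(C)(C)C)coc12
A4 | alternative 2 | (4R)-1-{5-[2,4-bis(tert-butyldimethylsilyloxy)phenyl]-4-oxo-4H-pyran-2-yl}-4-(tert-butyldimethylsilyloxy)-2-diazo-5-methylhex-5-en-1-one | C=C(C)[C@H](O[Si](C)(C)C(C)(C)C)CC(=[N+]=[N-])C(=O)c1cc(=O)c(-c2ccc(O[Si](C)(C)C(C)(C)C)cc2O[Si](C)(C)C(C)(C)C)co1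
A5 | alternative 2 | triisopropyl[(5-methylhex-4-en-1-ynyl)oxy]silane | CC(C)=CCC#CO[Si](C(C)C)(C(C)C)C(C)C
A6 | alternative 3 | 5,7-dihydroxy-2',4'-bis(tert-butyldimethylsilyloxy)-8-[(2R)-2-(tert-butyldimethylsilyloxy)-3-methylbut-3-enyl]-6-(3-methylbut-2-enyl)isoflavone | C=C(C)[C@H](O[Si](C)(C)C(C)(C)C)Cc1c(O)c(CC=C(C)C)c(O)c2c(=O)c(-c3ccc(O[Si](C)(C)C(C)(C)C)cc3O[Si](C)(C)C(C)(C)C)coc12
A7 | alternative 3 | methyl (6R)-4-{5-[2,4-bis(tert-butyldimethylsilyloxy)phenyl]-4-oxo-4H-pyran-2-yl}-6-(tert-butyldimethylsilyloxy)-7-methyl-2-(3-methylbut-2-enyl)-3-oxooct-7-enoate (mixture of epimers at C2 and C4) | C=C(C)[C@H](O[Si](C)(C)C(C)(C)C)CC(C(=O)C(CC=C(C)C)C(=O)OC)c1cc(=O)c(-c2ccc(O[Si](C)(C)C(C)(C)C)cc2O[Si](C)(C)C(C)(C)C)co1
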